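The route rests on disconnecting the trimethoxybenzoyl ring (ring A) across C-1–C-2 and C-5–C-6. Its para oxygens at C-2 and C-5, the methoxy at C-4 and the hydrogen at C-3 map onto a 2-silyloxy-4-methoxyfuran, and the vicinal ester carbon C-1 and methyl-bearing C-6 onto a but-2-ynoate. One cycloaddition and bridge opening therefore delivers the fully substituted ring A with its hindered depside ester already in place. The dienophile is the but-2-ynoate of the 4-hydroxyl of an orsellinate (ring B) carrying a 2-O-benzyl ether and an allyl ester, chosen so that the ring B carboxyl can later be freed without touching the benzyl ether; ring C is attached last.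

Key step: step 7

Remark: the target has no stereocentre and the oxygen-bridged cycloadduct 11 is a transient racemate, so all SMILES are written without stereodescriptors.

Step 1
Reactants: 1 orsellinic acid (2,4-dihydroxy-6-methylbenzoic acid)
Product: 2 allyl 2,4-dihydroxy-6-methylbenzoate (allyl orsellinate)
Conditions: allyl bromide, KHCO3, DMF, rt
Reagents that add atoms: allyl bromide, C=CCBr
Why: Carboxylate O-alkylation (SN2) with the weak base KHCO3 ionises only the carboxylic acid, so both phenols stay free, and room temperature avoids decarboxylation; the allyl ester is chosen because it can later be removed without loss of a benzyl ether.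

Step 2
Reactants: 2 allyl 2,4-dihydroxy-6-methylbenzoate
Product: 3 allyl 2-hydroxy-4-(methoxymethoxy)-6-methylbenzoate
Conditions: MOMCl (1.1 equiv), i-Pr2NEt, CH2Cl2, 0 °C
Reagents that add atoms: chloromethyl methyl ether, COCCl
Why: The 2-hydroxyl is tied up in a hydrogen bond to the ester carbonyl, so Williamson-type O-alkylation with one equivalent of the chloromethyl ether under amine base should take place at the free 4-hydroxyl only.

Step 3
Reactants: 3 allyl 2-hydroxy-4-(methoxymethoxy)-6-methylbenzoate
Product: 4 allyl 2-(benzyloxy)-4-(methoxymethoxy)-6-methylbenzoate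
Conditions: BnBr, K2CO3, DMF, 60 °C
Reagents that add atoms: benzyl bromide, BrCc1ccccc1
Why: Williamson etherification under forcing carbonate conditions alkylates the chelated phenol, and it is placed before the base-sensitive aryl ynoate exists, at a stage where acetal, allyl ester and arene are all inert to carbonate.

Step 4
Reactants: 4 allyl 2-(benzyloxy)-4-(methoxymethoxy)-6-methylbenzoate
Product: 5 allyl 2-(benzyloxy)-4-hydroxy-6-methylbenzoate
Conditions: HCl (cat.), MeOH/THF, 40 °C
Reagents that add atoms: none
Why: Acid-catalysed acetal exchange with methanol removes the phenolic methoxymethyl ether as dimethoxymethane, while the benzyl ether and the di-ortho-substituted allyl ester are stable to dilute methanolic HCl.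

Step 5
Reactants: 5 allyl 2-(benzyloxy)-4-hydroxy-6-methylbenzoate; 6 but-2-ynoic acid
Product: 8 allyl 2-(benzyloxy)-4-(but-2-ynoyloxy)-6-methylbenzoate, via O-acylisourea 7 (not isolated)
Conditions: DCC, DMAP (cat.), CH2Cl2, 0 °C to rt
Reagents that add atoms: none
Why: Steglich esterification (carbodiimide activation, DMAP acyl transfer) of the only free phenol gives the aryl but-2-ynoate under near-neutral conditions at low temperature, which keeps the ynoate from isomerising to an allenoate.

Step 6
Reactants: 9 4-methoxyfuran-2(5H)-one (methyl tetronate)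
Product: 10 tert-butyl[(4-methoxyfuran-2-yl)oxy]dimethylsilane
Conditions: TBSOTf, Et3N, CH2Cl2, 0 °C; used without chromatography
Reagents that add atoms: tert-butyldimethylsilyl trifluoromethanesulfonate, CC(C)(C)[Si](C)(C)OS(=O)(=O)C(F)(F)F
Why: Soft enolisation (O-silylation of the lactone carbonyl, then removal of a C-5 proton by the amine) gives the aromatic 2-silyloxyfuran, the standard preparation of silyloxyfurans from butenolides.

Step 7
Reactants: 8 allyl 2-(benzyloxy)-4-(but-2-ynoyloxy)-6-methylbenzoate; 10 tert-butyl[(4-methoxyfuran-2-yl)oxy]dimethylsilane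
Product: 12 allyl 2-(benzyloxy)-4-{[2-(tert-butyldimethylsilyloxy)-5-hydroxy-4-methoxy-6-methylbenzoyl]oxy}-6-methylbenzoate, via oxygen-bridged cycloadduct 11 (not isolated)
Conditions: 10 (3 equiv), toluene, 110 °C, sealed tube
Reagents that add atoms: none
Why: In a normal-electron-demand, asynchronous Diels–Alder reaction the electron-rich furan adds across C-2 and C-5 to the ynoate, C-5 (largest HOMO coefficient, alpha to the ring oxygen and beta to the 4-methoxy enol ether) bonding to the beta carbon and C-2 to the alpha carbon, to give the 1-silyloxy-7-oxanorbornadiene 11. The bridging C–O bond at the silyloxy-bearing bridgehead then ionises with help from the silyloxy lone pair and loss of the proton at the other bridgehead aromatises the ring, so the former furan oxygen becomes the C-5 hydroxyl next to the methyl group and the silyl ether sits at C-2 next to the ester. The closest known reaction type is the Diels–Alder addition of 2-silyloxy- and 2-alkoxyfurans to acetylenic esters with opening of the oxygen bridge to hydroquinone monoethers. Ring A is closed by intermolecular [4+2] cycloaddition, both new ring bonds (C-1–C-2 and C-5–C-6) being formed between the two components and none by cyclisation of a tether. No stereocentre is set, because the two bridgehead centres of racemic 11 are destroyed on aromatisation. The step needs regioselectivity only, which the matched polarisation of diene (both oxygen donors reinforce C-5) and dienophile (largest LUMO coefficient at the methyl-bearing beta carbon, lowered by the electron-poor aryl ester) should secure; a stepwise Mukaiyama–Michael and aldol-type closure would give the same connectivity.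

Step 8
Reactants: 12 allyl 2-(benzyloxy)-4-{[2-(tert-butyldimethylsilyloxy)-5-hydroxy-4-methoxy-6-methylbenzoyl]oxy}-6-methylbenzoate
Product: 15 allyl 2-(benzyloxy)-6-methyl-4-[(2,4,5-trimethoxy-6-methylbenzoyl)oxy]benzoate, via methyl ether 13 (not isolated), via cesium phenoxide 14 (not isolated)
Conditions: MeI (excess), K2CO3, DMF, rt, argon; then CsF, rt
Reagents that add atoms: iodomethane, CI
Why: Williamson methylation of the free 5-hydroxyl is followed by fluoride cleavage of the aryl silyl ether and immediate capture of the phenoxide by iodomethane (one-pot desilylation–alkylation), so no free hydroquinone is handled, and the di-ortho-substituted depside ester, allyl ester and benzyl ether are inert to carbonate and fluoride in dry DMF.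

Step 9
Reactants: 15 allyl 2-(benzyloxy)-6-methyl-4-[(2,4,5-trimethoxy-6-methylbenzoyl)oxy]benzoate
Product: 16 2-(benzyloxy)-6-methyl-4-[(2,4,5-trimethoxy-6-methylbenzoyl)oxy]benzoic acid
Conditions: Pd(PPh3)4 (cat.), morpholine, THF, rt
Reagents that add atoms: none
Why: Tsuji–Trost deallylation, in which zerovalent palladium ionises the allyl ester to a π-allyl complex that morpholine intercepts, frees the ring B carboxylic acid while the benzyl ether and the hindered depside ester are untouched.

Step 10
Reactants: 1 orsellinic acid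
Product: 17 benzyl 2,4-dihydroxy-6-methylbenzoate (benzyl orsellinate)
Conditions: BnBr, KHCO3, DMF, rt
Reagents that add atoms: benzyl bromide, BrCc1ccccc1
Why: The same selective carboxylate O-alkylation (SN2 with KHCO3) as in step 1 leaves both phenols free.

Step 11
Reactants: 16 2-(benzyloxy)-6-methyl-4-[(2,4,5-trimethoxy-6-methylbenzoyl)oxy]benzoic acid; 17 benzyl 2,4-dihydroxy-6-methylbenzoate
Product: 19 benzyl 4-({2-(benzyloxy)-6-methyl-4-[(2,4,5-trimethoxy-6-methylbenzoyl)oxy]benzoyl}oxy)-2-hydroxy-6-methylbenzoate, via mixed anhydride 18 (not isolated)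
Conditions: (CF3CO)2O, toluene, rt; then 17, rt
Reagents that add atoms: none
Why: Depside esterification through the mixed trifluoroacetic anhydride, an activation suited to di-ortho-substituted benzoic acids, acylates the unchelated 4-hydroxyl of 17, whose 2-hydroxyl is deactivated by its hydrogen bond to the ester carbonyl.

Step 12
Reactants: 19 benzyl 4-({2-(benzyloxy)-6-methyl-4-[(2,4,5-trimethoxy-6-methylbenzoyl)oxy]benzoyl}oxy)-2-hydroxy-6-methylbenzoate
Product: 20 2-hydroxy-4-({2-hydroxy-6-methyl-4-[(2,4,5-trimethoxy-6-methylbenzoyl)oxy]benzoyl}oxy)-6-methylbenzoic acid (target)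
Conditions: H2 (1 atm), 10% Pd/C, EtOAc, rt
Reagents that add atoms: none
Why: Catalytic hydrogenolysis cleaves the benzyl ether on ring B and the benzyl ester on ring C in one operation and leaves aryl esters and methyl ethers intact.

Compound list
1 | orsellinic acid (2,4-dihydroxy-6-methylbenzoic acid) | Cc1cc(O)cc(O)c1C(=O)O | starting material
2 | allyl 2,4-dihydroxy-6-methylbenzoate | Cc1cc(O)cc(O)c1C(=O)OCC=C | intermediate
3 | allyl 2-hydroxy-4-(methoxymethoxy)-6-methylbenzoate | COCOc1cc(C)c(C(=O)OCC=C)c(O)c1 | intermediate
4 | allyl 2-(benzyloxy)-4-(methoxymethoxy)-6-methylbenzoate | COCOc1cc(C)c(C(=O)OCC=C)c(OCc2ccccc2)c1 | intermediate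
5 | allyl 2-(benzyloxy)-4-hydroxy-6-methylbenzoate | Cc1cc(O)cc(OCc2ccccc2)c1C(=O)OCC=C | intermediate
6 | but-2-ynoic acid | CC#CC(=O)O | starting material
7 | O-(but-2-ynoyl)-N,N'-dicyclohexylisourea | CC#CC(=O)OC(=NC1CCCCC1)NC1CCCCC1 | intermediate (not isolated)
8 | allyl 2-(benzyloxy)-4-(but-2-ynoyloxy)-6-methylbenzoate | CC#CC(=O)Oc1cc(C)c(C(=O)OCC=C)c(OCc2ccccc2)c1 | intermediate
9 | 4-methoxyfuran-2(5H)-one (methyl tetronate) | COC1=CC(=O)OC1 | starting material
10 | tert-butyl[(4-methoxyfuran-2-yl)oxy]dimethylsilane | COc1coc(O[Si](C)(C)C(C)(C)C)c1 | intermediate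
11 | allyl 2-(benzyloxy)-4-{[1-(tert-butyldimethylsilyloxy)-5-methoxy-3-methyl-7-oxabicyclo[2.2.1]hepta-2,5-dien-2-yl]carbonyloxy}-6-methylbenzoate (racemic) | COC1=CC2(O[Si](C)(C)C(C)(C)C)OC1C(C)=C2C(=O)Oc3cc(C)c(C(=O)OCC=C)c(OCc4ccccc4)c3 | intermediate (not isolated)
12 | allyl 2-(benzyloxy)-4-{[2-(tert-butyldimethylsilyloxy)-5-hydroxy-4-methoxy-6-methylbenzoyl]oxy}-6-methylbenzoate | COc1cc(O[Si](C)(C)C(C)(C)C)c(C(=O)Oc2cc(C)c(C(=O)OCC=C)c(OCc3ccccc3)c2)c(C)c1O | intermediate
13 | allyl 2-(benzyloxy)-4-{[2-(tert-butyldimethylsilyloxy)-4,5-dimethoxy-6-methylbenzoyl]oxy}-6-methylbenzoate | COc1cc(O[Si](C)(C)C(C)(C)C)c(C(=O)Oc2cc(C)c(C(=O)OCC=C)c(OCc3ccccc3)c2)c(C)c1OC | intermediate (not isolated)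
14 | cesium phenoxide of allyl 2-(benzyloxy)-4-[(2-hydroxy-4,5-dimethoxy-6-methylbenzoyl)oxy]-6-methylbenzoate | COc1cc([O-])c(C(=O)Oc2cc(C)c(C(=O)OCC=C)c(OCc3ccccc3)c2)c(C)c1OC.[Cs+] | intermediate (not isolated)
15 | allyl 2-(benzyloxy)-6-methyl-4-[(2,4,5-trimethoxy-6-methylbenzoyl)oxy]benzoate | COc1cc(OC)c(C(=O)Oc2cc(C)c(C(=O)OCC=C)c(OCc3ccccc3)c2)c(C)c1OC | intermediate
16 | 2-(benzyloxy)-6-methyl-4-[(2,4,5-trimethoxy-6-methylbenzoyl)oxy]benzoic acid | COc1cc(OC)c(C(=O)Oc2cc(C)c(C(=O)O)c(OCc3ccccc3)c2)c(C)c1OC | intermediate
17 | benzyl 2,4-dihydroxy-6-methylbenzoate | Cc1cc(O)cc(O)c1C(=O)OCc1ccccc1 | intermediate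
18 | 2-(benzyloxy)-6-methyl-4-[(2,4,5-trimethoxy-6-methylbenzoyl)oxy]benzoic trifluoroacetic anhydride | COc1cc(OC)c(C(=O)Oc2cc(C)c(C(=O)OC(=O)C(F)(F)F)c(OCc3ccccc3)c2)c(C)c1OC | intermediate (not isolated)
19 | benzyl 4-({2-(benzyloxy)-6-methyl-4-[(2,4,5-trimethoxy-6-methylbenzoyl)oxy]benzoyl}oxy)-2-hydroxy-6-methylbenzoate | COc1cc(OC)c(C(=O)Oc2cc(C)c(C(=O)Oc3cc(C)c(C(=O)OCc4ccccc4)c(O)c3)c(OCc5ccccc5)c2)c(C)c1OC | intermediate
20 | 2-hydroxy-4-({2-hydroxy-6-methyl-4-[(2,4,5-trimethoxy-6-methylbenzoyl)oxy]benzoyl}oxy)-6-methylbenzoic acid | COc1cc(OC)c(C(=O)Oc2cc(C)c(C(=O)Oc3cc(C)c(C(=O)O)c(O)c3)c(O)c2)c(C)c1OC | target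

Total step count: 12. Longest linear sequence: 10 steps (steps 1, 2, 3, 4, 5, 7, 8, 9, 11, 12, from orsellinic acid).

Steps most likely to fail

Step 7. The beta-methyl ynoate is a sluggish dienophile. The silyloxyfuran may therefore decompose or lose its silyl group before it adds, or conjugate addition through furan C-5 may stop without ring closure. The fallback makes ring A from an aromatic acid and not by cycloaddition; it sets out from 5 and comes back at 15. Purchased 2,4,5-trimethoxybenzoic acid F1 would be ortho-lithiated at C-6 (s-BuLi, TMEDA, THF, −78 °C), the carboxylate and the 5-methoxy group directing together, and quenched with MeI to give 2,4,5-trimethoxy-6-methylbenzoic acid F2. F2 would then be esterified with phenol 5 through its mixed trifluoroacetic anhydride ((CF3CO)2O, toluene, rt) to give 15.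

Step 8. Once the silyl group is lost, the free phenoxide or fluoride in DMF may cleave the depside ester by acyl transfer, or the electron-rich phenoxide may be oxidised by air towards a quinone. The fallback avoids phenoxides and fluoride salts altogether; it sets out from 12 and comes back at 15. The free 5-hydroxyl would be methylated with trimethylsilyldiazomethane (MeOH/toluene, rt) to give 13, here isolated. The silyl ether would be cleaved under acidic conditions (HF·pyridine, THF, 0 °C) to the neutral phenol allyl 2-(benzyloxy)-4-[(2-hydroxy-4,5-dimethoxy-6-methylbenzoyl)oxy]-6-methylbenzoate F3, and this chelated phenol methylated under Purdie conditions (MeI, Ag2O, CH2Cl2, dark, rt) to give 15.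

Step 11. Acylation by the hindered mixed anhydride may be slow under the acidic conditions, so that electrophilic C-acylation of an electron-rich ring (C-3 of ring A, or ring C) or trifluoroacetylation of the phenol competes. The fallback forms the ester under basic conditions from an isolated acyl chloride; it sets out from 16 and comes back at 19. Acid 16 would be converted with oxalyl chloride and catalytic DMF (CH2Cl2, 0 °C) into 2-(benzyloxy)-6-methyl-4-[(2,4,5-trimethoxy-6-methylbenzoyl)oxy]benzoyl chloride F4, which would be added to 17 with Et3N and catalytic DMAP (CH2Cl2, 0 °C) to acylate the 4-hydroxyl and give 19.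

Further compounds
F1 | step 7 | 2,4,5-trimethoxybenzoic acid (purchased) | COc1cc(OC)c(C(=O)O)cc1OC
F2 | step 7 | 2,4,5-trimethoxy-6-methylbenzoic acid | COc1cc(OC)c(C(=O)O)c(C)c1OC
F3 | step 8 | allyl 2-(benzyloxy)-4-[(2-hydroxy-4,5-dimethoxy-6-methylbenzoyl)oxy]-6-methylbenzoate | COc1cc(O)c(C(=O)Oc2cc(C)c(C(=O)OCC=C)c(OCc3ccccc3)c2)c(C)c1OC
F4 | step 11 | 2-(benzyloxy)-6-methyl-4-[(2,4,5-trimethoxy-6-methylbenzoyl)oxy]benzoyl chloride | COc1cc(OC)c(C(=O)Oc2cc(C)c(C(=O)Cl)c(OCc3ccccc3)c2)c(C)c1OC
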